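Per day, the fraction of the substrate charged not yet found as product or trapped intermediate falls at 1.11 /d in the cedar run, read between 1.04 d and 3.00 d. Cedar is the flask asked about, followed so far.

in all of them: substrate 0.78 M; free catalyst 1.6 mM

| charge | coupling partner | capture agent | remark | time |
|---|---|---|---|---|
| cedar | 0.78 M | 0.78 M | the very flask that is asked about, followed so far |  |
| flask | 0.780 M | 0.780 M |  | 15 d |

cedar run (percent of the substrate charged)

| time / d | product / % | trapped intermediate / % |
|---|---|---|
| 0.208 | 11.1 | 3.5 |
| 0.625 | 33.3 | 14.5 |
| 1.04 | 48.4 | 20.9 |
| 1.67 | 59.8 | 26.0 |
| 2.50 | 65.9 | 29.0 |
| 3.00 | 66.9 | 29.6 |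

(each reading ± 1 percentage point)

- ratio of product to trapped intermediate at 1.0 h
- ratio of product to trapped intermediate at 15 d
- which of product and trapped intermediate there is more of at 15 d

- the numbers in the tables scatter by 1 percentage point (one standard deviation)
- steps that have been proposed: substrate + free catalyst -> free catalyst + open intermediate; free catalyst + open intermediate <-> catalyst intermediate; coupling partner + catalyst intermediate -> free catalyst + product; open intermediate + capture agent -> trapped intermediate

From the last cedar reading, the ratio of product to trapped intermediate, multiplied by the capture agent charged per substrate charged, is

σ = 2.26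

This is the selectivity factor. The capture agent enters it as a factor, and the proposed capture step is first order in capture agent.

The cedar run in slow motion begins with the first reading at 0.208 d, where the ratio reads 3.17. That rests on 3.5 % of trapped intermediate with a scatter of 1 percentage point, so it does not stand clear of σ. In the middle, the ratio reads 2.30 at 0.625 d and 2.30 at 1.67 d, while product and trapped intermediate climb together. At the end, 3.50 % remains uncounted at 3.00 d, with a half-time of 0.624 d. The final proposed steps to product and to trapped intermediate are written one-way, while the step forming catalyst intermediate is written reversible.

My reckoning for cedar sets the ratio to σ at both asked times: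

product share at the end = σ/(1+σ) = 69.3 %

The forecast gives 2.7 at 1.0 h, 2.25 at 15 d, and product ahead. Its grounds for the early value, where it parts from my reckoning: “Catalyst is freest at the start and partner/capture ratio is highest, so branching may favour product.”

    substrate + free catalyst → free catalyst + open intermediate (k = 360 /M/h)
    free catalyst + open intermediate ⇌ catalyst intermediate (K = 2.10 /M, k = 36.0 /M/h)
    coupling partner + catalyst intermediate → free catalyst + product (k = 99.0 /M/h)
    open intermediate + capture agent → trapped intermediate (k = 0.0240 /M/h)

The cedar flask gives 2.28 at 1.0 h and 2.28 at 15 d, level with each other, so the early ratio stands below the forecast's 2.7 and beside σ = 2.26. product leads, 69.5 % against 30.5 %. The neighbouring flask holds the same recipe but 0.47 M of capture agent, 0.603 equiv. There σ gives 3.75 at 15 d, and the simulation gives 3.73, ending with 78.9 % of product and 21.1 % of trapped intermediate.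

Readings and results come from a simulation for an exercise, noise included.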